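## Analysis of the target

Target 21 is a tetrasubstituted oxolane: O1, C2 bearing a 4-hydroxyphenyl group, C3 bearing a 2,4-dihydroxybenzoyl group, C4 bearing a 4-hydroxybenzyl group and C5 bearing a 2,4-dihydroxyphenyl group. The four ring carbons are contiguous stereocentres, (2S,3S,4S,5R). The aryl groups at C2 and C5 are cis, the benzyl group at C4 is cis to the C5 aryl group, and the aroyl group at C3 is trans to both neighbours. C3 is α to the ketone, can be equilibrated and sits in the less crowded arrangement. C4 and C5 cannot be corrected later, so their cis relation has to be set kinetically. Both ring C–O bonds are benzylic and carry para (at C5 also ortho) oxygen donors, so strong protic or Lewis acids can ionise them and scramble C2 and C5. The six phenols therefore need a protecting group that leaves under neutral conditions. The strategy rests on the array aroyl carbon–C3–C4. If the aroyl carbon is read as a former ring member that sat between C3 and C4 of a 2,6-cis-diaryl dihydropyran, a 1,2-shift of C4 onto C3 contracts that ring to the oxolane and pushes the carbon out as the aryl ketone.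

## Retrosynthetic reasoning

**21 from 20.** The last disconnection removes six O–benzyl bonds. Benzyl ethers are used on all six phenols because hydrogenolysis is neutral and leaves the acid-prone bis-benzylic ring ether and the C3 centre alone. The forward step has to stop before the ring C–O bonds are cleaved.

**20 from 17.** The C3–C4 bond of the oxolane is cut and the aroyl carbon is put back between C3 and C4, giving the 4-aryl-5,6-dihydro-2H-pyran 17. Pyran C2, C3, C5 and C6 become oxolane C2, C3, C4 and C5; pyran C4 becomes the carbonyl carbon. The cut turns a stereochemical problem on a five-membered ring into one on a six-membered ring, where the three substituents of 17 are all cis and can be placed by chair-controlled reactions. The ketone oxidation state also arrives without a separate step. The forward reaction must deliver an electrophilic oxidant to alkene carbon C3, make the benzyl-bearing ring carbon migrate rather than the aryl group, and keep the configuration of the migrating carbon.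

**17 from 15 and 16.** The bond between pyran C4 and its aryl group is cut to enol triflate 15 and boronic acid 16. This brings the most electron-rich arene in late and fixes the alkene position without an elimination. The forward step is a cross-coupling on a hindered alkenyl triflate.

**15 from 13.** The triflate is traced to the enolate of a 2,6-cis tetrahydropyran-4-one, but not through an isolated saturated ketone. Catalytic hydrogenation of a pyranone alkene would set cis centres but would also strip aryl benzyl ethers, and a later enolisation would have to choose between two α positions. Both problems disappear if the enone sits on the side of the future oxolane C2. In the 2,3-cis dihydropyranone 13, conjugate hydride addition creates that centre and generates only the required enolate, which is trapped as 15. The forward step needs axial hydride delivery so that the new aryl-bearing centre ends cis to the two existing substituents.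

**13 from 12.** The O1–C6 bond of the pyranone is cut to the β-hydroxy ynone 12. The forward step is a 6-endo addition of the hydroxyl group to the ynone and must run without acid so that the benzylic alcohol and the α-centre survive.

**12 from 9 and 10.** The bond between the ketone carbon and the alkyne is cut to the N-methoxy-N-methylamide 9 and alkyne 10, a ketone synthesis that stops at the ynone.

**9 from 8, 8 from 4 and 5, 4 from 1 and 2.** The C2–C3 bond of the propanoyl chain (the future oxolane C4–C5 bond) is cut as a syn aldol between imide 4 and aldehyde 5. A syn aldol maps onto the 2,3-cis dihydropyranone, so this auxiliary-controlled step sets the absolute configuration of the route and the non-equilibratable cis pair. The (R)-configured auxiliary 2 is required. Imide 4 comes from acid 1 and 2 by N-acylation.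

## Alternatives that were turned down

**Alternative 1:** Prins cyclisation–pinacol shift.
- Disconnection: C4–C5 and C2–C3, back to an open-chain aryl acetal built on a (Z)-allylic 1,2-diol.
- Forward key step: a tetravalent tin halide would open the acetal to an oxocarbenium ion at the future C5, which adds to the Z alkene (C4–C5). The cation at C3 is then quenched by a pinacol shift of C2 from the carbinol carbon, which leaves as the formyl group of aldehyde A1.
- For it: two C–C bonds, the ring and three stereo-relationships arise in one step from an acyclic precursor. A chair-like transition state favours the 2,5-cis arrangement and the Z geometry maps onto the 4,5-cis pair. In bonds formed per step it is stronger than the chosen route.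
- Against it: the oxocarbenium ion carries a 2,4-dialkoxyphenyl group and is too stabilised to attack a plain 1,2-disubstituted alkene readily, and the cation formed at C3 is secondary and unassisted. The para-alkoxy-activated benzylic C2–O bond can itself ionise under the Lewis acid. A hydride on the secondary carbinol carbon can shift in place of C2. A1 still needs aryl-metal addition and oxidation, through an epimerisable α-formyl centre, before deprotection.
- Comparison: the chosen route rearranges a preformed ring in which three centres are already fixed, uses no strong Lewis acid and unveils the aryl ketone directly.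

**Alternative 2:** donor–acceptor cyclopropane plus aldehyde.
- Disconnection: O1–C5 and C2–C3, back to an aryl aldehyde (C2, O1) and a trans 2-aryl-3-benzylcyclopropane-1,1-diester (C3–C5).
- Forward key step: divalent tin triflate would activate the diester, the aldehyde oxygen would open the ring at the aryl-bearing carbon with inversion, and the malonate carbon would close onto the oxocarbenium carbon to give A2.
- For it: this formal [3+2] annulation has the best precedent of all four approaches for cis-2,5-diaryl oxolanes. It is catalytic, convergent and transfers the cyclopropane configuration. On precedent and convergence it is stronger than the chosen route.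
- Against it: an enantioenriched, fully substituted trans cyclopropane diester is hard to obtain. A 2,4-dioxygenated donor ring opens so easily that the invertive pathway leaks, hence the deactivating acetates in A2 and a second protecting-group pattern. The extra benzyl substituent slows the invertive attack. C3 arrives as a geminal diester, so dealkoxycarbonylation, ester-to-aryl-ketone conversion, adjustment of C3 and protecting-group exchange add four or more steps.
- Comparison: the chosen route delivers C3 at the correct oxidation level with its aryl group in the ring-forming event and ends with a single deprotection.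

**Alternative 3:** decarboxylative radical cyclisation.
- Disconnection: C4–C5, back to an α-aryl-α-alkoxy carboxylic acid whose ether oxygen already links C5 to C2 and which carries a styrene-type alkene.
- Forward key step: photocatalytic decarboxylation would give the α-alkoxy benzylic radical at C5, which closes 5-exo-trig onto the alkene. A thiol reduces the resulting benzylic radical to give silyl ether A3.
- For it: neutral, room-temperature conditions that tolerate benzyl ethers, with C2 and C3 set beforehand by closed-shell chemistry. In mildness of the key step it is stronger than the chosen route, whose key step releases a sulfonic acid.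
- Against it: two stereocentres (C4 and C5) must be set by a planar, delocalised radical whose cis preference in such closures is modest. The ether between two secondary benzylic carbons must be made without loss of configuration. A3 holds the C3 substituent at the alcohol level, so desilylation, oxidation, aryl addition and a second oxidation are needed before deprotection.
- Comparison: the chosen route fixes the C4/C5 pair by an aldol of predictable sense and reaches 21 one step after the key step.

Key step: step 8

## Route

Assumption: compounds 1, 2, 5, 10 and 16 are taken as purchasable.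

Step 1
Reactants: 1 3-[4-(benzyloxy)phenyl]propanoic acid; 2 (4R)-4-benzyl-1,3-oxazolidin-2-one
Product: 4 (4R)-4-benzyl-3-{3-[4-(benzyloxy)phenyl]propanoyl}-1,3-oxazolidin-2-one, via mixed pivalic anhydride 3 (not isolated)
Conditions: PivCl, Et3N, THF, −20 °C; then 2, LiCl, −20 °C → rt
Reagents that add atoms: none
Why: N-acylation of the oxazolidinone by a mixed anhydride with LiCl assistance is a standard way to load the auxiliary; no stereocentre is formed and the benzyl ether is inert.

Step 2
Reactants: 4 (4R)-4-benzyl-3-{3-[4-(benzyloxy)phenyl]propanoyl}-1,3-oxazolidin-2-one; 5 2,4-bis(benzyloxy)benzaldehyde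
Product: 8 (4R)-4-benzyl-3-{(2R,3R)-3-[2,4-bis(benzyloxy)phenyl]-2-[4-(benzyloxy)benzyl]-3-hydroxypropanoyl}-1,3-oxazolidin-2-one, via dibutylboron Z-enolate 6 (not isolated), via dibutylboron aldolate 7 (not isolated)
Conditions: Bu2BOTf, i-Pr2NEt, CH2Cl2, 0 °C; then 5, −78 → 0 °C; then pH 7 buffer, MeOH, H2O2, 0 °C
Reagents that add atoms: none
Why: Evans syn aldol: the Z-boron enolate reacts through a Zimmerman–Traxler chair and the (R)-benzyl group of the auxiliary shields one enolate face, so both new centres should arise syn as (2R,3R). They become C4 and C5 of the oxolane.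

Step 3
Reactants: 8 (4R)-4-benzyl-3-{(2R,3R)-3-[2,4-bis(benzyloxy)phenyl]-2-[4-(benzyloxy)benzyl]-3-hydroxypropanoyl}-1,3-oxazolidin-2-one
Product: 9 (2R,3R)-3-[2,4-bis(benzyloxy)phenyl]-2-[4-(benzyloxy)benzyl]-3-hydroxy-N-methoxy-N-methylpropanamide
Conditions: Me3Al, MeONHMe·HCl, THF, −10 → 0 °C; then aq. potassium sodium tartrate
Reagents that add atoms: N,O-dimethylhydroxylamine hydrochloride, CNOC.Cl
Why: Aluminium-amide transamidation to the Weinreb amide; the free β-hydroxyl binds aluminium and directs attack to the exocyclic carbonyl. The two stereocentres are not touched and auxiliary 2 is released for recovery.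

Step 4
Reactants: 9 (2R,3R)-3-[2,4-bis(benzyloxy)phenyl]-2-[4-(benzyloxy)benzyl]-3-hydroxy-N-methoxy-N-methylpropanamide; 10 1-(benzyloxy)-4-ethynylbenzene
Product: 12 (1R,2R)-1-[2,4-bis(benzyloxy)phenyl]-2-[4-(benzyloxy)benzyl]-5-[4-(benzyloxy)phenyl]-1-hydroxypent-4-yn-3-one, via lithium arylacetylide 11 (not isolated)
Conditions: 10, n-BuLi, THF, −78 °C; then 9, −78 → 0 °C; then aq. NH4Cl
Reagents that add atoms: none
Why: Weinreb ketone synthesis with excess acetylide (the first equivalent is spent on the hydroxyl); the chelated tetrahedral adduct prevents double addition and the weakly basic acetylide should not enolise the α-centre.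

Step 5
Reactants: 12 (1R,2R)-1-[2,4-bis(benzyloxy)phenyl]-2-[4-(benzyloxy)benzyl]-5-[4-(benzyloxy)phenyl]-1-hydroxypent-4-yn-3-one
Product: 13 (2R,3R)-2-[2,4-bis(benzyloxy)phenyl]-3-[4-(benzyloxy)benzyl]-6-[4-(benzyloxy)phenyl]-2,3-dihydro-4H-pyran-4-one
Conditions: (Ph3P)AuNTf2 (5 mol %), CH2Cl2, rt
Reagents that add atoms: none
Why: Monovalent gold activates the ynone triple bond for 6-endo-dig attack of the β-hydroxyl, a known cycloisomerisation of β-hydroxy ynones to 2,3-dihydro-4H-pyran-4-ones. The neutral conditions should leave the benzylic carbinol and the α-centre untouched, so the syn aldol becomes the 2,3-cis ring.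

Step 6
Reactants: 13 (2R,3R)-2-[2,4-bis(benzyloxy)phenyl]-3-[4-(benzyloxy)benzyl]-6-[4-(benzyloxy)phenyl]-2,3-dihydro-4H-pyran-4-one
Product: 15 (2S,5R,6R)-6-[2,4-bis(benzyloxy)phenyl]-5-[4-(benzyloxy)benzyl]-2-[4-(benzyloxy)phenyl]-5,6-dihydro-2H-pyran-4-yl trifluoromethanesulfonate, via lithium enolate 14 (not isolated)
Conditions: LiBH(s-Bu)3, THF, −78 °C; then 2-[N,N-bis(trifluoromethylsulfonyl)amino]-5-chloropyridine, −78 → −20 °C; then aq. NH4Cl
Reagents that add atoms: 2-[N,N-bis(trifluoromethylsulfonyl)amino]-5-chloropyridine, FC(F)(F)S(=O)(=O)N(c1ccc(Cl)cn1)S(=O)(=O)C(F)(F)F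
Why: Conjugate reduction of the vinylogous ester with in situ O-triflation of the enolate (reductive enol triflate formation), which forms the enolate only towards the reduced carbon. Hydride should add axially to the aryl-bearing enone terminus, on the face away from the pseudoaxial benzyl group with the C2 aryl group pseudoequatorial, so the new centre (future oxolane C2, S) ends cis to both existing substituents.

Step 7
Reactants: 15 (2S,5R,6R)-6-[2,4-bis(benzyloxy)phenyl]-5-[4-(benzyloxy)benzyl]-2-[4-(benzyloxy)phenyl]-5,6-dihydro-2H-pyran-4-yl trifluoromethanesulfonate; 16 [2,4-bis(benzyloxy)phenyl]boronic acid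
Product: 17 (2S,5S,6R)-4,6-bis[2,4-bis(benzyloxy)phenyl]-5-[4-(benzyloxy)benzyl]-2-[4-(benzyloxy)phenyl]-5,6-dihydro-2H-pyran
Conditions: Pd(PPh3)4 (5 mol %), K3PO4, 1,4-dioxane/H2O, 60 °C
Reagents that add atoms: none
Why: Suzuki–Miyaura coupling of an alkenyl triflate: zerovalent palladium inserts into the C–OTf bond and the boronate transfers the 2,4-bis(benzyloxy)phenyl group; no stereocentre takes part.

Step 8
Reactants: 17 (2S,5S,6R)-4,6-bis[2,4-bis(benzyloxy)phenyl]-5-[4-(benzyloxy)benzyl]-2-[4-(benzyloxy)phenyl]-5,6-dihydro-2H-pyran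
Product: 20 [2,4-bis(benzyloxy)phenyl]{(2S,3S,4S,5R)-5-[2,4-bis(benzyloxy)phenyl]-4-[4-(benzyloxy)benzyl]-2-[4-(benzyloxy)phenyl]oxolan-3-yl}methanone, via methoxy iodane adduct 18 (not isolated), via methoxycarbenium tosylate 19 (not isolated)
Conditions: PhI(OH)OTs, MeOH/H2O (95:5), 0 °C → rt; then aq. NaHCO3
Reagents that add atoms: water, O
Why: Proposed new method: the trivalent iodine of PhI(OH)OTs should add to alkene carbon C3 of 17 from the face opposite the pseudoaxial C5 benzyl group, and methanol caps the C4 cation, which the 2,4-bis(benzyloxy)phenyl ring stabilises, giving adduct 18 with an equatorial C–I bond. In that chair the ring bond C4–C5 is antiperiplanar to C3–I, so C5 shifts to C3 as iodobenzene leaves, pushed by the methoxy oxygen, and the former ring carbon C4 becomes the exocyclic cation 19, which water converts into the aryl ketone. The closest known reaction type is the oxidative ring contraction of cycloalkenes and 1,2-dihydronaphthalenes by this reagent in methanol, together with the related rearrangement of arylalkenes to α-aryl ketones; it has not been shown on a dihydropyran with an allylic ring oxygen. The oxolane is closed by a 1,2-alkyl shift (ring contraction, six to five) that forms the C3–C4 bond of 20, not by a cyclisation. The one new stereocentre, oxolane C3, is set by inversion at the iodine-bearing carbon, which places the aroyl group trans to both neighbours; this is also the thermodynamically preferred arrangement of this epimerisable centre. The migrating carbon keeps its configuration, so the 4,5-cis pair is preserved, and C2 and C5 are not involved. The step needs ring-carbon and not aryl migration; this is secured because the C4 aryl group is gauche to the equatorial C–I bond in the only chair that keeps both flanking aryl groups equatorial, and the nucleophilic styrene-type alkene should outrun the alkoxyarenes for the iodine reagent in methanol at 0 °C.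

Step 9
Reactants: 20 [2,4-bis(benzyloxy)phenyl]{(2S,3S,4S,5R)-5-[2,4-bis(benzyloxy)phenyl]-4-[4-(benzyloxy)benzyl]-2-[4-(benzyloxy)phenyl]oxolan-3-yl}methanone
Product: 21 (2,4-dihydroxyphenyl)[(2S,3S,4S,5R)-5-(2,4-dihydroxyphenyl)-4-(4-hydroxybenzyl)-2-(4-hydroxyphenyl)oxolan-3-yl]methanone
Conditions: H2 (1 atm), Pd/C, EtOAc/MeOH, rt
Reagents that add atoms: none
Why: Hydrogenolysis of the six aryl benzyl ethers under neutral conditions; aryl benzyl ethers cleave faster than the ring benzylic ether bonds and the hydrogen-bonded ortho-hydroxyaryl ketone resists reduction. The reaction is stopped once the benzyl groups are gone, so the four stereocentres should be unchanged.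

## Compound list

1 | 3-[4-(benzyloxy)phenyl]propanoic acid | OC(=O)CCc1ccc(OCc2ccccc2)cc1 | starting material
2 | (4R)-4-benzyl-1,3-oxazolidin-2-one | O=C1N[C@H](Cc2ccccc2)CO1 | starting material
3 | 3-[4-(benzyloxy)phenyl]propanoic 2,2-dimethylpropanoic anhydride | CC(C)(C)C(=O)OC(=O)CCc1ccc(OCc2ccccc2)cc1 | intermediate
4 | (4R)-4-benzyl-3-{3-[4-(benzyloxy)phenyl]propanoyl}-1,3-oxazolidin-2-one | O=C(CCc1ccc(OCc2ccccc2)cc1)N1[C@H](Cc2ccccc2)COC1=O | intermediate
5 | 2,4-bis(benzyloxy)benzaldehyde | O=Cc1ccc(OCc2ccccc2)cc1OCc1ccccc1 | starting material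
6 | (4R)-4-benzyl-3-{(1Z)-3-[4-(benzyloxy)phenyl]-1-[(dibutylboranyl)oxy]prop-1-en-1-yl}-1,3-oxazolidin-2-one | CCCCB(CCCC)O/C(=C\Cc1ccc(OCc2ccccc2)cc1)N1[C@H](Cc2ccccc2)COC1=O | intermediate
7 | (4R)-4-benzyl-3-{(2R,3R)-3-[2,4-bis(benzyloxy)phenyl]-2-[4-(benzyloxy)benzyl]-3-[(dibutylboranyl)oxy]propanoyl}-1,3-oxazolidin-2-one | O=C(N1[C@H](Cc2ccccc2)COC1=O)[C@H](Cc1ccc(OCc2ccccc2)cc1)[C@@H](OB(CCCC)CCCC)c1ccc(OCc2ccccc2)cc1OCc1ccccc1 | intermediate
8 | (4R)-4-benzyl-3-{(2R,3R)-3-[2,4-bis(benzyloxy)phenyl]-2-[4-(benzyloxy)benzyl]-3-hydroxypropanoyl}-1,3-oxazolidin-2-one | O=C(N1[C@H](Cc2ccccc2)COC1=O)[C@H](Cc1ccc(OCc2ccccc2)cc1)[C@@H](O)c1ccc(OCc2ccccc2)cc1OCc1ccccc1 | intermediate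
9 | (2R,3R)-3-[2,4-bis(benzyloxy)phenyl]-2-[4-(benzyloxy)benzyl]-3-hydroxy-N-methoxy-N-methylpropanamide | CON(C)C(=O)[C@H](Cc1ccc(OCc2ccccc2)cc1)[C@@H](O)c1ccc(OCc2ccccc2)cc1OCc1ccccc1 | intermediate
10 | 1-(benzyloxy)-4-ethynylbenzene | C#Cc1ccc(OCc2ccccc2)cc1 | starting material
11 | lithium [4-(benzyloxy)phenyl]acetylide | [Li]C#Cc1ccc(OCc2ccccc2)cc1 | intermediate
12 | (1R,2R)-1-[2,4-bis(benzyloxy)phenyl]-2-[4-(benzyloxy)benzyl]-5-[4-(benzyloxy)phenyl]-1-hydroxypent-4-yn-3-one | O=C(C#Cc1ccc(OCc2ccccc2)cc1)[C@H](Cc1ccc(OCc2ccccc2)cc1)[C@@H](O)c1ccc(OCc2ccccc2)cc1OCc1ccccc1 | intermediate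
13 | (2R,3R)-2-[2,4-bis(benzyloxy)phenyl]-3-[4-(benzyloxy)benzyl]-6-[4-(benzyloxy)phenyl]-2,3-dihydro-4H-pyran-4-one (2,3-cis) | O1C(c2ccc(OCc3ccccc3)cc2)=CC(=O)[C@H](Cc2ccc(OCc3ccccc3)cc2)[C@@H]1c1ccc(OCc2ccccc2)cc1OCc1ccccc1 | intermediate
14 | lithium (2S,5R,6R)-6-[2,4-bis(benzyloxy)phenyl]-5-[4-(benzyloxy)benzyl]-2-[4-(benzyloxy)phenyl]-5,6-dihydro-2H-pyran-4-olate | O1[C@H](c2ccc(OCc3ccccc3)cc2)C=C(O[Li])[C@H](Cc2ccc(OCc3ccccc3)cc2)[C@@H]1c1ccc(OCc2ccccc2)cc1OCc1ccccc1 | intermediate
15 | (2S,5R,6R)-6-[2,4-bis(benzyloxy)phenyl]-5-[4-(benzyloxy)benzyl]-2-[4-(benzyloxy)phenyl]-5,6-dihydro-2H-pyran-4-yl trifluoromethanesulfonate (2,5,6-all-cis) | O1[C@H](c2ccc(OCc3ccccc3)cc2)C=C(OS(=O)(=O)C(F)(F)F)[C@H](Cc2ccc(OCc3ccccc3)cc2)[C@@H]1c1ccc(OCc2ccccc2)cc1OCc1ccccc1 | intermediate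
16 | [2,4-bis(benzyloxy)phenyl]boronic acid | OB(O)c1ccc(OCc2ccccc2)cc1OCc1ccccc1 | starting material
17 | (2S,5S,6R)-4,6-bis[2,4-bis(benzyloxy)phenyl]-5-[4-(benzyloxy)benzyl]-2-[4-(benzyloxy)phenyl]-5,6-dihydro-2H-pyran (2,5,6-all-cis) | O1[C@H](c2ccc(OCc3ccccc3)cc2)C=C(c2ccc(OCc3ccccc3)cc2OCc2ccccc2)[C@H](Cc2ccc(OCc3ccccc3)cc2)[C@@H]1c1ccc(OCc2ccccc2)cc1OCc1ccccc1 | intermediate
18 | {4,6-bis[2,4-bis(benzyloxy)phenyl]-5-[4-(benzyloxy)benzyl]-2-[4-(benzyloxy)phenyl]-4-methoxyoxan-3-yl}(phenyl)iodanyl 4-methylbenzenesulfonate; iodine on the ring face opposite the C2, C5 and C6 substituents, configuration at C4 left open | O1[C@H](c2ccc(OCc3ccccc3)cc2)[C@@H](I(c2ccccc2)OS(=O)(=O)c2ccc(C)cc2)C(OC)(c2ccc(OCc3ccccc3)cc2OCc2ccccc2)[C@H](Cc2ccc(OCc3ccccc3)cc2)[C@@H]1c1ccc(OCc2ccccc2)cc1OCc1ccccc1 | intermediate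
19 | {[2,4-bis(benzyloxy)phenyl][(2S,3S,4S,5R)-5-[2,4-bis(benzyloxy)phenyl]-4-[4-(benzyloxy)benzyl]-2-[4-(benzyloxy)phenyl]oxolan-3-yl]methylidene}(methyl)oxonium 4-methylbenzenesulfonate | C[O+]=C(c1ccc(OCc2ccccc2)cc1OCc1ccccc1)[C@H]1[C@H](Cc2ccc(OCc3ccccc3)cc2)[C@H](c2ccc(OCc3ccccc3)cc2OCc2ccccc2)O[C@@H]1c1ccc(OCc2ccccc2)cc1.Cc1ccc(cc1)S([O-])(=O)=O | intermediate
20 | [2,4-bis(benzyloxy)phenyl]{(2S,3S,4S,5R)-5-[2,4-bis(benzyloxy)phenyl]-4-[4-(benzyloxy)benzyl]-2-[4-(benzyloxy)phenyl]oxolan-3-yl}methanone | O=C(c1ccc(OCc2ccccc2)cc1OCc1ccccc1)[C@H]1[C@H](Cc2ccc(OCc3ccccc3)cc2)[C@H](c2ccc(OCc3ccccc3)cc2OCc2ccccc2)O[C@@H]1c1ccc(OCc2ccccc2)cc1 | intermediate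
21 | (2,4-dihydroxyphenyl)[(2S,3S,4S,5R)-5-(2,4-dihydroxyphenyl)-4-(4-hydroxybenzyl)-2-(4-hydroxyphenyl)oxolan-3-yl]methanone | O=C(c1ccc(O)cc1O)[C@H]1[C@H](Cc2ccc(O)cc2)[C@H](c2ccc(O)cc2O)O[C@@H]1c1ccc(O)cc1 | target

Total step count: 9. Longest linear sequence: 9 steps (1 to 21).

## Least certain steps

**Step 8 (key step, proposed new method).** Most likely failure is diversion of the iodine adduct, for several reasons:
- Solvent capture can give vicinal dimethoxylation.
- The ring oxygen or the C2 hydrogen can shift in place of the ring carbon, because several groups can assist the loss of iodobenzene.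
- The iodine reagent can attack the dialkoxyarenes, which are strong nucleophiles.
- The sulfonic acid released can ionise the allylic, benzylic C2–O bond.

The fallback sets out from 17 and uses known chemistry. OsO4 (cat.) with N-methylmorpholine N-oxide in acetone/water should dihydroxylate the alkene from the face opposite the three ring substituents to give the cis-diol F1. MsCl and Et3N at −20 °C should sulfonylate only the secondary hydroxyl to give the hydroxy mesylate F2. Et3Al in CH2Cl2 at −78 °C then triggers the pinacol-type shift of the ring carbon antiperiplanar to the equatorial mesylate, which returns to 20 with the same configuration.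

**Step 6.** Hydride may attack the carbonyl carbon instead of the aryl-substituted enone terminus, which is deactivated by the para-alkoxyaryl group. The enolate may also open the ring by β-elimination of the ring alkoxide before it is triflated. The fallback sets out from 13. Copper hydride conjugate reduction (Cu(OAc)2·H2O, 1,2-bis(diphenylphosphino)benzene, polymethylhydrosiloxane, t-BuOH, toluene) should give the saturated all-cis ketone F3. Kinetic deprotonation at the CH2 flank with KN(SiMe3)2 at −78 °C and the same triflating agent then returns to 15. Regiocontrol then rests on kinetic enolisation instead of on the reduction.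

**Step 5.** The electron-rich benzylic alcohol may ionise and lose water, or the aldol may revert, before the hydroxyl adds to the alkyne. The fallback sets out from 12. Et2NH in EtOH at rt adds to the ynone to give the enaminone F4. Pyridinium p-toluenesulfonate in toluene then closes the ring by addition–elimination with loss of diethylamine, which returns to 13.

**Step 7.** Protodeboronation of the ortho,para-dialkoxy boronic acid in aqueous base may outrun transmetalation onto the hindered alkenylpalladium intermediate. The fallback sets out from 15 and reverses the polarity. PdCl2(dppf), bis(pinacolato)diboron and KOAc in dioxane give the alkenyl boronate F5. Coupling with 1-bromo-2,4-bis(benzyloxy)benzene (Pd(PPh3)4, K3PO4) returns to 17.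

**Step 9.** Hydrogenolysis may continue into the ring benzylic C–O bonds, most easily at C5 once its ortho and para phenols are free, or reduce the ketone. The fallback sets out from 20 and replaces reduction by Lewis-acid dealkylation: BCl3 with pentamethylbenzene as benzyl-cation scavenger in CH2Cl2 at −78 °C gives 21 directly. It makes no new compound (F0).

## Further compounds

F1 | step 8 | 4,6-bis[2,4-bis(benzyloxy)phenyl]-5-[4-(benzyloxy)benzyl]-2-[4-(benzyloxy)phenyl]oxane-3,4-diol (2,5,6-cis substituents; 3,4-cis diol on the opposite ring face) | O1[C@H](c2ccc(OCc3ccccc3)cc2)[C@@H](O)[C@](O)(c2ccc(OCc3ccccc3)cc2OCc2ccccc2)[C@H](Cc2ccc(OCc3ccccc3)cc2)[C@@H]1c1ccc(OCc2ccccc2)cc1OCc1ccccc1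
F2 | step 8 | 4,6-bis[2,4-bis(benzyloxy)phenyl]-5-[4-(benzyloxy)benzyl]-2-[4-(benzyloxy)phenyl]-4-hydroxyoxan-3-yl methanesulfonate (same configuration as F1) | O1[C@H](c2ccc(OCc3ccccc3)cc2)[C@@H](OS(C)(=O)=O)[C@](O)(c2ccc(OCc3ccccc3)cc2OCc2ccccc2)[C@H](Cc2ccc(OCc3ccccc3)cc2)[C@@H]1c1ccc(OCc2ccccc2)cc1OCc1ccccc1
F3 | step 6 | (2R,3R,6S)-2-[2,4-bis(benzyloxy)phenyl]-3-[4-(benzyloxy)benzyl]-6-[4-(benzyloxy)phenyl]oxan-4-one | O1[C@H](c2ccc(OCc3ccccc3)cc2)CC(=O)[C@H](Cc2ccc(OCc3ccccc3)cc2)[C@@H]1c1ccc(OCc2ccccc2)cc1OCc1ccccc1
F4 | step 5 | (1R,2R,4E)-1-[2,4-bis(benzyloxy)phenyl]-2-[4-(benzyloxy)benzyl]-5-[4-(benzyloxy)phenyl]-5-(diethylamino)-1-hydroxypent-4-en-3-one | CCN(CC)/C(c1ccc(OCc2ccccc2)cc1)=C/C(=O)[C@H](Cc1ccc(OCc2ccccc2)cc1)[C@@H](O)c1ccc(OCc2ccccc2)cc1OCc1ccccc1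
F5 | step 7 | 2-{(2S,5S,6R)-6-[2,4-bis(benzyloxy)phenyl]-5-[4-(benzyloxy)benzyl]-2-[4-(benzyloxy)phenyl]-5,6-dihydro-2H-pyran-4-yl}-4,4,5,5-tetramethyl-1,3,2-dioxaborolane | O1[C@H](c2ccc(OCc3ccccc3)cc2)C=C(B2OC(C)(C)C(C)(C)O2)[C@H](Cc2ccc(OCc3ccccc3)cc2)[C@@H]1c1ccc(OCc2ccccc2)cc1OCc1ccccc1
F0 | step 9 | none | none
A1 | alternative 1 | (2S,3S,4S,5R)-5-[2,4-bis(benzyloxy)phenyl]-4-[4-(benzyloxy)benzyl]-2-[4-(benzyloxy)phenyl]oxolane-3-carbaldehyde | O=C[C@H]1[C@H](Cc2ccc(OCc3ccccc3)cc2)[C@H](c2ccc(OCc3ccccc3)cc2OCc2ccccc2)O[C@@H]1c1ccc(OCc2ccccc2)cc1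
A2 | alternative 2 | dimethyl (2R,4S,5R)-5-[2,4-bis(acetyloxy)phenyl]-4-[4-(benzyloxy)benzyl]-2-[4-(benzyloxy)phenyl]oxolane-3,3-dicarboxylate | COC(=O)C1(C(=O)OC)[C@H](Cc2ccc(OCc3ccccc3)cc2)[C@H](c2ccc(OC(C)=O)cc2OC(C)=O)O[C@@H]1c1ccc(OCc2ccccc2)cc1
A3 | alternative 3 | tert-butyl({(2S,3R,4S,5R)-5-[2,4-bis(benzyloxy)phenyl]-4-[4-(benzyloxy)benzyl]-2-[4-(benzyloxy)phenyl]oxolan-3-yl}methoxy)dimethylsilane | CC(C)(C)[Si](C)(C)OC[C@H]1[C@H](Cc2ccc(OCc3ccccc3)cc2)[C@H](c2ccc(OCc3ccccc3)cc2OCc2ccccc2)O[C@@H]1c1ccc(OCc2ccccc2)cc1
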